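**Strategy**

The dimer is cut at the C4(upper)–C6(lower) bond into two molecules of one monomer, the flavan-3,4-diol mollisacacidin, so a single ring synthesis serves both halves. Ring C of the monomer is disconnected at O1–C8a and C2–C3: O1 and C2 are the carbonyl group of a 3,4-dioxygenated benzaldehyde, C3 is the enolisable α-carbon of a C4 aryl ketone, and that ketone, ortho to C8a on ring A, activates a C8a–F bond. The key step joins the enol silane of this 2-fluoroaryl ketone with the aldehyde by catalytic asymmetric Mukaiyama aldol addition and in-flask SNAr closure, setting C2 and C3. Debenzylation, C4 reduction and acid-mediated self-condensation follow.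

Key step: step 3

Assumption: the (S,S) antipode of the bisphosphoramide in step 3, and the (R) antipode of the sulfinamide in its fallback, are taken to deliver C3 to the Si face of aldehyde 7 (the face that gives 2R); if a test aldol shows the opposite sense, the mirror-image controller is used.

**Route**

Step 1
Reactants: 1 4-(benzyloxy)-1-bromo-2-fluorobenzene; 2 2-(benzyloxy)-N-methoxy-N-methylacetamide
Product: 5 2-(benzyloxy)-1-[4-(benzyloxy)-2-fluorophenyl]ethan-1-one, via arylmagnesium chloride 3 (not isolated), via magnesium hemiaminal adduct 4 (not isolated)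
Conditions: iPrMgCl·LiCl, THF, −15 to 0 °C; then 2, 0 °C to rt; aq NH4Cl
Reagents that add atoms: none
Why: Halogen–magnesium exchange with the turbo-Grignard reagent is accelerated by the ortho fluorine, and the aryl Grignard adds once to the Weinreb amide through a chelated tetrahedral adduct that releases the ketone only on work-up (Weinreb ketone synthesis).

Step 2
Reactants: 5 2-(benzyloxy)-1-[4-(benzyloxy)-2-fluorophenyl]ethan-1-one
Product: 6 (Z)-{[2-(benzyloxy)-1-(4-(benzyloxy)-2-fluorophenyl)ethenyl]oxy}trimethylsilane
Conditions: Me3SiOTf, Et3N, CH2Cl2, 0 °C; non-aqueous work-up, used crude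
Reagents that add atoms: trimethylsilyl trifluoromethanesulfonate, C[Si](C)(C)OS(=O)(=O)C(F)(F)F
Why: Soft enolisation with Me3SiOTf/Et3N can only take place toward C3 and should give mainly the Z silyl enol ether, whose geometry is not critical for the next step (silyl enol ether formation).

Step 3
Reactants: 6 (Z)-silyl enol ether; 7 3,4-bis(benzyloxy)benzaldehyde
Product: 10 (2R,3R)-3,7-bis(benzyloxy)-2-[3,4-bis(benzyloxy)phenyl]-2,3-dihydro-4H-chromen-4-one, via trichlorosilyl aldolate 8 (not isolated), via cesium alkoxide 9 (not isolated)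
Conditions: SiCl4 (1.5 equiv), (S,S)-bisphosphoramide (binaphthyldiamine-derived, pentane-1,5-diyl-linked, 5 mol%), iPr2NEt (10 mol%), CH2Cl2, −78 °C; then CsF (excess), DMF, −78 to 20 °C, same flask; pH 7 phosphate buffer
Reagents that add atoms: none
Why: The phosphoramide-bound trichlorosilyl cation made from SiCl4 activates only aldehyde 7, the C3 terminus of enol silane 6 adds to its carbonyl carbon through an open transition state to give silyl aldolate 8 (C2–C3 bond), and fluoride then strips silicon to alkoxide 9, whose oxygen attacks C8a and expels fluoride through a Meisenheimer adduct (O1–C8a bond). The closest known reaction types are the Lewis-base-catalysed SiCl4 Mukaiyama aldol addition of ketone enol silanes and α-oxygenated silyl nucleophiles to aromatic aldehydes, and the closure of chroman-4-ones by intramolecular SNAr of β-alkoxides on 2-fluoroaryl ketones. Ring C closes in the 6-exo-trig addition–elimination mode. C2 is controlled by the catalyst (Si-face attack on 7 gives 2R) and C3 by the anti preference of the open transition state (3R), which is also the more stable trans, diequatorial arrangement in the chromanone. The step needs ring closure to outrun retro-aldol cleavage of 9, which the C4 carbonyl ortho to the C–F bond, the six-membered closure and the low temperature should secure.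

Step 4
Reactants: 10 (2R,3R)-tetra-O-benzyl dihydroflavonol
Product: 11 (2R,3R)-2-(3,4-dihydroxyphenyl)-3,7-dihydroxy-2,3-dihydro-4H-chromen-4-one ((2R,3R)-fustin)
Conditions: H2 (1 atm), 10% Pd/C, EtOAc/MeOH, rt, stopped once debenzylation is complete
Reagents that add atoms: none
Why: Catalytic hydrogenolysis removes the four O-benzyl groups under neutral conditions faster than it reduces the electron-rich aryl ketone or cleaves the benzylic C2–O1 bond, and leaves C2 and C3 untouched.

Step 5
Reactants: 11 (2R,3R)-fustin
Product: 12 (2R,3S,4R)-2-(3,4-dihydroxyphenyl)-3,4-dihydro-2H-chromene-3,4,7-triol (mollisacacidin, 2,3-trans-3,4-trans)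
Conditions: NaBH4, EtOH, 0 °C to rt; dilute AcOH to pH 6
Reagents that add atoms: none
Why: Borohydride reduction of the dihydroflavonol carbonyl by axial hydride delivery to the half-chair with equatorial 2-aryl and 3-OH groups places the new 4-OH equatorial, trans to the 3-OH (4R), which is the usual outcome of NaBH4 reduction of 2,3-trans-dihydroflavonols.

Step 6
Reactants: 12 mollisacacidin (two molecules)
Product: 14 (2R,3S,4R)-2-(3,4-dihydroxyphenyl)-6-[(2R,3S,4R)-2-(3,4-dihydroxyphenyl)-3,7-dihydroxy-3,4-dihydro-2H-chromen-4-yl]-3,4-dihydro-2H-chromene-3,4,7-triol, via flavan-4-yl cation 13 (not isolated)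
Conditions: 0.1 M aq HCl, 25 °C, argon, stopped near one-third conversion; Sephadex LH-20 (EtOH), recovered 12 recycled
Reagents that add atoms: none
Why: Acid ionises the benzylic 4-OH of one molecule to cation 13, stabilised by O1 and the para 7-OH, and ring A of a second molecule attacks through C6 (ortho to its 7-OH, para to O1, less hindered than C8) on the face anti to the 3-OH, which sets the 3,4-trans (4R) interflavan bond while the lower unit keeps its diol (biomimetic Friedel–Crafts coupling of a flavan-4-yl cation).

**Compound list**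

1 | 4-(benzyloxy)-1-bromo-2-fluorobenzene | Brc1ccc(OCc2ccccc2)cc1F | starting material
2 | 2-(benzyloxy)-N-methoxy-N-methylacetamide | CON(C)C(=O)COCc1ccccc1 | starting material
3 | [4-(benzyloxy)-2-fluorophenyl]magnesium chloride | Cl[Mg]c1ccc(OCc2ccccc2)cc1F | intermediate (not isolated)
4 | chloromagnesium 2-(benzyloxy)-1-[4-(benzyloxy)-2-fluorophenyl]-1-[methoxy(methyl)amino]ethan-1-olate | CON(C)C(O[Mg]Cl)(COCc1ccccc1)c1ccc(OCc2ccccc2)cc1F | intermediate (not isolated)
5 | 2-(benzyloxy)-1-[4-(benzyloxy)-2-fluorophenyl]ethan-1-one | O=C(COCc1ccccc1)c1ccc(OCc2ccccc2)cc1F | intermediate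
6 | (Z)-{[2-(benzyloxy)-1-(4-(benzyloxy)-2-fluorophenyl)ethenyl]oxy}trimethylsilane | C[Si](C)(C)O/C(=C\OCc1ccccc1)c1ccc(OCc2ccccc2)cc1F | intermediate
7 | 3,4-bis(benzyloxy)benzaldehyde | O=Cc1ccc(OCc2ccccc2)c(OCc2ccccc2)c1 | starting material
8 | (2R,3R)-2-(benzyloxy)-1-[4-(benzyloxy)-2-fluorophenyl]-3-[3,4-bis(benzyloxy)phenyl]-3-[(trichlorosilyl)oxy]propan-1-one | Cl[Si](Cl)(Cl)O[C@H](c1ccc(OCc2ccccc2)c(OCc2ccccc2)c1)[C@@H](OCc1ccccc1)C(=O)c1ccc(OCc2ccccc2)cc1F | intermediate (not isolated)
9 | cesium (1R,2R)-2-(benzyloxy)-3-[4-(benzyloxy)-2-fluorophenyl]-1-[3,4-bis(benzyloxy)phenyl]-3-oxopropan-1-olate | [Cs+].[O-][C@H](c1ccc(OCc2ccccc2)c(OCc2ccccc2)c1)[C@@H](OCc1ccccc1)C(=O)c1ccc(OCc2ccccc2)cc1F | intermediate (not isolated)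
10 | (2R,3R)-3,7-bis(benzyloxy)-2-[3,4-bis(benzyloxy)phenyl]-2,3-dihydro-4H-chromen-4-one | O=C1c2ccc(OCc3ccccc3)cc2O[C@H](c2ccc(OCc3ccccc3)c(OCc3ccccc3)c2)[C@H]1OCc1ccccc1 | intermediate
11 | (2R,3R)-2-(3,4-dihydroxyphenyl)-3,7-dihydroxy-2,3-dihydro-4H-chromen-4-one (fustin) | O=C1c2ccc(O)cc2O[C@H](c2ccc(O)c(O)c2)[C@H]1O | intermediate
12 | (2R,3S,4R)-2-(3,4-dihydroxyphenyl)-3,4-dihydro-2H-chromene-3,4,7-triol (mollisacacidin) | Oc1ccc2c(c1)O[C@H](c1ccc(O)c(O)c1)[C@@H](O)[C@@H]2O | intermediate
13 | (2R,3S)-2-(3,4-dihydroxyphenyl)-3,7-dihydroxy-3,4-dihydro-2H-chromen-4-ylium | Oc1ccc2c(c1)O[C@H](c1ccc(O)c(O)c1)[C@@H](O)[CH+]2 | intermediate (not isolated)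
14 | (2R,3S,4R)-2-(3,4-dihydroxyphenyl)-6-[(2R,3S,4R)-2-(3,4-dihydroxyphenyl)-3,7-dihydroxy-3,4-dihydro-2H-chromen-4-yl]-3,4-dihydro-2H-chromene-3,4,7-triol | Oc1ccc2c(c1)O[C@H](c1ccc(O)c(O)c1)[C@@H](O)[C@@H]2c1cc2c(cc1O)O[C@H](c1ccc(O)c(O)c1)[C@@H](O)[C@@H]2O | target

**Count and risks**

Total step count: 6. Longest linear sequence: 6 steps (1 to 14).

Steps most likely to fail:

Step 3. Retro-aldol cleavage of the alkoxide before ring closure, followed by re-addition outside catalyst control, would erode enantiopurity; base-induced opening of ring C after closure would do the same. The fallback sets out from ketone 5. Condensation with (R)-2-methylpropane-2-sulfinamide (Ti(OEt)4, THF, 60 °C) gives the N-sulfinyl ketimine F1. Its lithium aza-enolate (LDA, THF, −78 °C) adds to 7 under auxiliary control, and on warming with DMPU the lithium alkoxide closes onto C8a, so the same two bonds form in one operation to give the cyclic sulfinyl imine F2. Because the controller stays on the molecule, any reversal re-adds under the same control and the minor isomers are separable diastereomers. Brief treatment with 1 M HCl in THF at 0 °C hydrolyses the C=N bond and brings the route back to 10.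

Step 6. Chain growth beyond the dimer is likely because the product keeps an ionisable 4-OH and a nucleophilic ring A; attack through C8 or on the 3-OH face and epimerisation of the lower 4-OH through reversible ionisation are further losses.

Step 4. Over-reduction of the C4 carbonyl and hydrogenolytic opening of the benzylic C2–O1 bond of ring C may compete with debenzylation. The fallback sets out from 10 and comes back at 11: non-reductive debenzylation with BCl3 and pentamethylbenzene as benzyl-cation scavenger in CH2Cl2 at −78 °C, which makes no new compound, F0.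

**Further compounds**

F1 | step 3 | (R)-N-{2-(benzyloxy)-1-[4-(benzyloxy)-2-fluorophenyl]ethylidene}-2-methylpropane-2-sulfinamide (C=N geometry interconverting) | CC(C)(C)[S@@](=O)N=C(COCc1ccccc1)c1ccc(OCc2ccccc2)cc1F
F2 | step 3 | (R)-N-{(2R,3S)-3,7-bis(benzyloxy)-2-[3,4-bis(benzyloxy)phenyl]-2,3-dihydro-4H-chromen-4-ylidene}-2-methylpropane-2-sulfinamide | CC(C)(C)[S@@](=O)N=C1c2ccc(OCc3ccccc3)cc2O[C@H](c2ccc(OCc3ccccc3)c(OCc3ccccc3)c2)[C@H]1OCc1ccccc1
F0 | step 4 | none | none
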